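## Structural features

The target is a para-depside: two benzene rings joined only by an aryl ester running from the carboxyl carbon on C1 of ring B to O-4' of ring A. There is no stereocentre, so no stereochemical relationship has to be set. Ring A is an olivetolic acid unit (C1' carboxylic acid, C2' hydroxyl, C4' ester oxygen, C6' pentyl). Ring B is a 3-chloro-2-hydroxy-4-methoxy-6-propylbenzoyl unit. The fragile points are the depside ester (an activated aryl ester, cleaved or transacylated by alkoxide, hydroxide and unhindered amines), the free salicylic acid of ring A (prone to decarboxylation on heating in acid) and the two chelated phenols, which must stay free. The difficulty is threefold: the ester carbonyl lies between two ortho substituents (C2 hydroxyl, C6 propyl), so acylation with an activated ring B acid is hindered; the chlorine must go to C3, between hydroxyl and methoxy, and not to C5; and one of three phenolic oxygens must be methylated while one of two carboxyls stays free. The plan exploits the polyketide pattern of ring B: oxygens on C2 and C4, alkyl on C6 and carboxyl on C1 are what a C2-to-C7 aldol fold of a 3,5,7-trioxodecanoyl chain delivers, and C1 of that chain is the depside carbonyl. Ring B can therefore be grown on an ester already attached to O-4' of ring A, and the late substituents are placed by the difference between the single unchelated phenol and the chelated ones.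

## Logic of the disconnections

**15 from 14.** The O–allyl bond of the ring A carboxylate is cut. The carboxyl has to be masked through the ketene, base, methylation and chlorination stages. The allyl ester is chosen because it comes off under neutral conditions, which puts on the last step the demand that it touch neither the depside ester nor the C–Cl bond (no hydroxide, no hydrogenolysis).

**14 from 13.** The C3–Cl bond of ring B is cut. In 13 ring B carries one free phenol, whose only open ortho position is C3, so a phenol-directed chlorination can be asked to find it. The forward step must prefer C3 over C5 (para to that phenol) and ring B over the less electron-rich ring A.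

**13 from 12.** The O-4–methyl bond is cut. 12 has exactly one unchelated phenol, so no protecting group is needed. The base must be mild enough to leave the depside ester intact.

**12 from 10 (key step).** The C1–C6 bond of ring B (C2–C7 of the chain) is cut and the arene is unfolded into the acyclic triketo ester. This removes ring B and its whole substitution pattern in one move and avoids acylating a phenol with a 2,6-disubstituted benzoic acid. The forward aldol must beat the two closures that expel the ring A aryl oxide.

**10 from 5 and 8, through 9.** The ester bond O-4'–C1 is cut. Addition of a phenol to an acylketene needs neither activating agent nor base, and it joins two fragments of similar size. The demand is that 9 be intercepted by the unchelated phenol of 8 faster than it reacts with its own enol or with itself.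

**5 from 3 and 4; 3 from 1 and 2.** The chain bonds C6–C7 and C4–C5 (decanoyl numbering) are cut. Both are Claisen-type acylations of dioxinone-stabilised anions, and the dioxinone ring carries C1–C3 of the chain as a latent ketene. The first must be gamma-selective and the second must occur at the terminal carbon of a dianion without over-reaction.

**8 from 7; 7 from 6.** The O–allyl bond and then the C1'–carboxyl bond are cut. 6 has the full carbon and oxygen pattern of ring A except the carboxyl. The demands are carboxylation ortho to one hydroxyl and para to the other, and alkylation of the carboxylate only.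

## Other disconnections considered

**Alternative 1:** The cut goes through two bonds of ring A, C6'–pentyl and C1'–carboxyl.
- Forward step: 1-fluoro-3,5-dimethoxybenzene A1 would be metalated between fluorine and methoxy and eliminate fluoride to 3,5-dimethoxybenzyne A2. Pentyllithium A3 would add at the aryne carbon remote from the methoxy group, and the aryllithium would be carboxylated to 2,4-dimethoxy-6-pentylbenzoic acid A4.
- In favour: one flask, three components, and a regiochemistry fixed by the inductive stabilisation of the aryl anion next to methoxy. On mechanism this is at least the equal of, and probably more secure than, the reversible chelate-controlled carboxylation of step 3.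
- Against: it builds the part of the target that least needs building, since 6 already holds the ring A pattern. A4 arrives with both oxygens methylated, and removing the 4'-methyl ether, which has no chelation assistance, needs strong Lewis acid conditions under which a 2,4-dioxygenated benzoic acid tends to decarboxylate. It contributes nothing to ring B, the depside bond or the chlorine.
- Comparison: on structure it covers one ring only. On step economy it replaces steps 3 and 4 by at least three operations (aryne step, double demethylation, allylation), so it is the weaker choice here.

**Alternative 2:** The cut takes out the depside carbonyl carbon, breaking C1–carbonyl and carbonyl–O-4'.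
- Forward step: 2-chloro-4-iodo-1,3-dimethoxy-5-propylbenzene A5 and tert-butyl 2,4-dihydroxy-6-pentylbenzoate A6 would be joined under a CO atmosphere by palladium-catalysed carbonylative esterification (Pd(OAc)2, Xantphos, NEt3). The product would be tert-butyl 4-(3-chloro-2,4-dimethoxy-6-propylbenzoyloxy)-2-hydroxy-6-pentylbenzoate A7.
- In favour: chlorine and both ring B oxygens are fixed before the union, so the regiochemical question of step 8 does not arise; on this point it is the better plan. The carbonyl comes from CO, so no hindered acid is activated, and convergence is equal to that of the chosen route.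
- Against: A5 is a pentasubstituted iodoarene needing its own sequence (chlorination between the oxygens of a dimethylated 5-propylresorcinol, then iodination). Oxidative addition and CO insertion at an iodide flanked by methoxy and propyl are slow, and the hindered aroyl-palladium species must be captured by a weakly nucleophilic phenol. A7 still needs selective removal of the ring B 2-O-methyl group in the presence of the depside ester, plus ester cleavage.
- Comparison: on structure it is stronger in pre-installed substituents. On mechanism the intermolecular carbonylation at a di-ortho-substituted centre is less assured than an intramolecular aldol. On step economy it is no shorter than nine steps.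

**Alternative 3:** The cut is a [4+2] disconnection of ring B at C1–C2 and C5–C6.
- Forward step: allyl 4-(hex-2-ynoyloxy)-2-hydroxy-6-pentylbenzoate A8, reached from 8 by simple acylation, would react with 2-chloro-1,3-dimethoxy-1-(trimethylsilyloxy)buta-1,3-diene A9 in a Diels–Alder addition. The nucleophilic CH2 terminus of the diene would bond to the propyl-bearing alkyne carbon, and loss of methanol would give the arene A10, which is the same compound as 14.
- In favour: like the chosen plan it grows ring B on an ester already in place. It also delivers the O-methyl group and the chlorine in their final positions by construction, so steps 7 and 8 disappear. On regiocontrol and on step count (about six steps overall) it is the better plan.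
- Against: an internal ynoate with a beta-alkyl group is a sluggish dienophile. The chlorine lowers the nucleophilicity of the diene and adds bulk at the bond-forming ketene acetal carbon, so forcing temperatures are expected, at which an O-silyl ketene acetal is thermally and protolytically labile, the more so beside a free phenol.
- Comparison: on structure it is equal in concept and superior in what it pre-installs. On mechanism the chosen aldol fold rests on the innate reactivity of a poly-beta-carbonyl chain and on close analogy, whereas the cycloaddition of a tetrasubstituted chlorinated diene is the less predictable event. The chosen plan is preferred for the dependability of its ring-forming step.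

Key step: step 6

Remark on the chemistry: the connectivities of 10 and 12 agree with the target and need no change, but two points of rationale are corrected. In 10 the methylenes C4 and C6, each between two ketones, are at least as acidic as C2. The closure is 6-exo-trig and is allowed both as enolendo (C2=C3 ketone enolate) and as enolexo (ester enolate). The N-methoxy-N-methylamide 4 is assumed to be a catalogue reagent and is used instead of the acid chloride because its tetrahedral adduct prevents over-reaction.

## Route

Step 1
Reactants: 1 2,2,6-trimethyl-4H-1,3-dioxin-4-one; 2 acetyl chloride
Product: 3 2,2-dimethyl-6-(2-oxopropyl)-4H-1,3-dioxin-4-one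
Conditions: 1 (2 equiv), LiN(SiMe3)2 (2 equiv), THF, −78 °C; then 2 (1 equiv), −78 °C; 1 M HCl
Reagents that add atoms: none
Why: Deprotonation of the 6-methyl group gives the vinylogous ester dienolate, which is C-acylated at the gamma carbon (Claisen-type acylation); the second equivalent of dienolate takes up the acidic proton of the beta-keto product, so the acid chloride is limiting and surplus 1 is recovered.

Step 2
Reactants: 3 2,2-dimethyl-6-(2-oxopropyl)-4H-1,3-dioxin-4-one; 4 N-methoxy-N-methylbutanamide
Product: 5 6-(2,4-dioxoheptyl)-2,2-dimethyl-4H-1,3-dioxin-4-one
Conditions: LiN(iPr)2 (2.1 equiv), THF, −78 °C; then 4 (1.0 equiv), −78 to −30 °C; 1 M HCl, 0 °C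
Reagents that add atoms: none
Why: Double deprotonation gives the 1,3-dicarbonyl dianion, whose terminal, less stabilised carbanion attacks the N-methoxy-N-methylamide (dianion Claisen acylation); the chelated tetrahedral adduct persists until the acid quench, so neither a second addition nor proton transfer from the product can interfere.

Step 3
Reactants: 6 olivetol (5-pentylbenzene-1,3-diol)
Product: 7 olivetolic acid (2,4-dihydroxy-6-pentylbenzoic acid)
Conditions: MeOMgOCO2Me (2 M in DMF, 4 equiv), 120 °C, N2 stream; then cold 3 M HCl
Reagents that add atoms: methyl magnesium carbonate, COC(=O)O[Mg]OC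
Why: Kolbe–Schmitt-type ortho-carboxylation of the magnesium phenoxide, driven by formation of the magnesium salicylate chelate; the position ortho to one oxygen and para to the other is the more nucleophilic ortho site and leads to 7.

Step 4
Reactants: 7 olivetolic acid
Product: 8 allyl 2,4-dihydroxy-6-pentylbenzoate
Conditions: allyl bromide (1.05 equiv), KHCO3 (1.2 equiv), DMF, rt
Reagents that add atoms: allyl bromide, C=CCBr
Why: Hydrogen carbonate ionises only the carboxylic acid, so SN2 alkylation gives the allyl ester and leaves both phenols free; room temperature avoids decarboxylation of the salicylic acid.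

Step 5
Reactants: 5 6-(2,4-dioxoheptyl)-2,2-dimethyl-4H-1,3-dioxin-4-one; 8 allyl 2,4-dihydroxy-6-pentylbenzoate
Product: 10 allyl 2-hydroxy-6-pentyl-4-(3,5,7-trioxodecanoyloxy)benzoate, via acylketene 3,5,7-trioxodec-1-en-1-one 9 (not isolated)
Conditions: 8 (1.2 equiv), toluene (0.1 M), 110 °C, 1 h; evaporation, crude 10 used at once
Reagents that add atoms: none
Why: Thermal retro-[4+2] fragmentation of the dioxinone releases acetone and the acylketene, which adds the only unchelated phenol of 8 (O-4') without base or activating agent, a reaction type established for phenols and dioxinones; the hydrogen-bonded 2'-hydroxyl is far less nucleophilic, and the excess of 8 at moderate concentration favours intermolecular capture.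

Step 6
Reactants: 10 allyl 2-hydroxy-6-pentyl-4-(3,5,7-trioxodecanoyloxy)benzoate
Product: 12 allyl 4-(2,4-dihydroxy-6-propylbenzoyloxy)-2-hydroxy-6-pentylbenzoate, via cyclic aldol adduct 11 (not isolated)
Conditions: Et3N (2 equiv), CH2Cl2, 0 °C to rt; then HCl (4 M in dioxane), rt
Reagents that add atoms: none
Why: Et3N enolises the poly-beta-carbonyl chain reversibly; C4 and C6 are at least as acidic as C2, but their enolates have no six-membered C–C closure that keeps the ester, so the reaction funnels through the C2 enolate, which adds to the C7 ketone and gives aldol 11 (chain bond C2–C7, the C1–C6 bond of ring B). The closure is 6-exo-trig at the C7 carbonyl; the nucleophilic double bond lies inside the new ring when written as the C2=C3 ketone enolate (enolendo) and outside it when written as the ester enolate (enolexo), and Baldwin's rules allow both for a six-membered ring. Acid then removes the C7 hydroxyl as one molecule of water and the C3 and C5 ketones enolise, which makes the sequence irreversible and gives the 2,4-dihydroxy-6-propylbenzoate. The closest known reaction type is the biomimetic aldol cycloaromatisation of 3,5,7-triketo esters to resorcylates used in dioxinone-based resorcylate synthesis. The two sp3 centres of 11 are transient and are erased on aromatisation, so no stereocontrol is needed. The selectivity required is C-attack at C7 over attack of the C5 enol oxygen (lactonisation to a 4-hydroxy-2-pyranone) or of C6 (Claisen closure to an acylphloroglucinol) on the ester carbonyl, both of which would expel the ring A aryl oxide. A weak, non-nucleophilic amine in an aprotic solvent at low temperature followed by acid favours the aldol path, whereas alkoxides, magnesium salts or hot acid favour the other two; the chelated 2'-hydroxyl and the allyl ester are spectators.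

Step 7
Reactants: 12 allyl 4-(2,4-dihydroxy-6-propylbenzoyloxy)-2-hydroxy-6-pentylbenzoate
Product: 13 allyl 2-hydroxy-4-(2-hydroxy-4-methoxy-6-propylbenzoyloxy)-6-pentylbenzoate
Conditions: MeI (1.1 equiv), K2CO3 (1.1 equiv), acetone, rt
Reagents that add atoms: iodomethane, CI
Why: Williamson ether synthesis on the only unchelated and most acidic phenol (O-4 of ring B, para to the ester carbonyl); the two hydrogen-bonded ortho-hydroxyls resist alkylation with one equivalent at room temperature, and anhydrous carbonate in acetone spares the depside ester.

Step 8
Reactants: 13 allyl 2-hydroxy-4-(2-hydroxy-4-methoxy-6-propylbenzoyloxy)-6-pentylbenzoate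
Product: 14 allyl 4-(3-chloro-2-hydroxy-4-methoxy-6-propylbenzoyloxy)-2-hydroxy-6-pentylbenzoate
Conditions: SO2Cl2 (1.05 equiv, slow addition), 2,2,6,6-tetramethylpiperidine (10 mol %), toluene, 0 °C to rt, dark
Reagents that add atoms: sulfuryl chloride, O=S(=O)(Cl)Cl
Why: Amine-catalysed ortho-selective electrophilic chlorination of a phenol: the hindered amine is chlorinated in situ and delivers chlorine through a hydrogen bond to the phenol, and C3 is the only free ortho position of the ring B hydroxyl and is further activated by the neighbouring methoxy. Ring A, with an acyloxy in place of methoxy, is much less nucleophilic, and the electron-poor terminal allyl alkene should not react under ionic conditions at low temperature.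

Step 9
Reactants: 14 allyl 4-(3-chloro-2-hydroxy-4-methoxy-6-propylbenzoyloxy)-2-hydroxy-6-pentylbenzoate
Product: 15 4-(3-chloro-2-hydroxy-4-methoxy-6-propylbenzoyloxy)-2-hydroxy-6-pentylbenzoic acid
Conditions: Pd(PPh3)4 (5 mol %), N-methylaniline (3 equiv), THF, rt; 1 M HCl wash
Reagents that add atoms: none
Why: Tsuji–Trost-type deallylation: zerovalent palladium ionises the allyl ester to a pi-allyl complex and the carboxylate, and the weakly basic, poorly acylated aniline captures the allyl group; the conditions are neutral, so the depside ester, the aryl chloride and the phenols are untouched.

## Compound list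

1 | 2,2,6-trimethyl-4H-1,3-dioxin-4-one | CC1=CC(=O)OC(C)(C)O1 | starting material
2 | acetyl chloride | CC(=O)Cl | starting material
3 | 2,2-dimethyl-6-(2-oxopropyl)-4H-1,3-dioxin-4-one | CC(=O)CC1=CC(=O)OC(C)(C)O1 | intermediate
4 | N-methoxy-N-methylbutanamide | CCCC(=O)N(C)OC | starting material
5 | 6-(2,4-dioxoheptyl)-2,2-dimethyl-4H-1,3-dioxin-4-one | CCCC(=O)CC(=O)CC1=CC(=O)OC(C)(C)O1 | intermediate
6 | olivetol (5-pentylbenzene-1,3-diol) | CCCCCc1cc(O)cc(O)c1 | starting material
7 | olivetolic acid (2,4-dihydroxy-6-pentylbenzoic acid) | CCCCCc1cc(O)cc(O)c1C(=O)O | intermediate
8 | allyl 2,4-dihydroxy-6-pentylbenzoate | CCCCCc1cc(O)cc(O)c1C(=O)OCC=C | intermediate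
9 | 3,5,7-trioxodec-1-en-1-one (acylketene, formed in the flask) | CCCC(=O)CC(=O)CC(=O)C=C=O | intermediate
10 | allyl 2-hydroxy-6-pentyl-4-(3,5,7-trioxodecanoyloxy)benzoate | CCCCCc1cc(OC(=O)CC(=O)CC(=O)CC(=O)CCC)cc(O)c1C(=O)OCC=C | intermediate
11 | allyl 2-hydroxy-4-[(2-hydroxy-4,6-dioxo-2-propylcyclohexane-1-carbonyl)oxy]-6-pentylbenzoate (cyclic aldol adduct, formed in the flask; mixture of diastereomers and enol tautomers, configuration undefined and erased in the same step) | CCCCCc1cc(OC(=O)C2C(=O)CC(=O)CC2(O)CCC)cc(O)c1C(=O)OCC=C | intermediate
12 | allyl 4-(2,4-dihydroxy-6-propylbenzoyloxy)-2-hydroxy-6-pentylbenzoate | CCCCCc1cc(OC(=O)c2c(CCC)cc(O)cc2O)cc(O)c1C(=O)OCC=C | intermediate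
13 | allyl 2-hydroxy-4-(2-hydroxy-4-methoxy-6-propylbenzoyloxy)-6-pentylbenzoate | CCCCCc1cc(OC(=O)c2c(CCC)cc(OC)cc2O)cc(O)c1C(=O)OCC=C | intermediate
14 | allyl 4-(3-chloro-2-hydroxy-4-methoxy-6-propylbenzoyloxy)-2-hydroxy-6-pentylbenzoate | CCCCCc1cc(OC(=O)c2c(CCC)cc(OC)c(Cl)c2O)cc(O)c1C(=O)OCC=C | intermediate
15 | 4-(3-chloro-2-hydroxy-4-methoxy-6-propylbenzoyloxy)-2-hydroxy-6-pentylbenzoic acid | CCCCCc1cc(OC(=O)c2c(CCC)cc(OC)c(Cl)c2O)cc(O)c1C(=O)O | target

## Step count and least certain steps

Total step count: 9. Longest linear sequence: 7 steps (1, 2, 5, 6, 7, 8, 9); the ring A branch (steps 3 and 4) joins at step 5.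

**Step 6 (key step).** The most likely failure is acyl transfer within the chain with loss of the ring A aryl oxide, by attack of the C5 enol oxygen or of C6 on the ester carbonyl. An aryl ester is a far better leaving group than the alkyl esters for which this fold is well established.
Fallback: let the same aldol fold take place while the carboxyl is still locked in the dioxinone, and make the depside bond by classical esterification. It sets out from 5. Et3N in CH2Cl2 and then acid should close the ring onto the dioxinone and give 7-hydroxy-2,2-dimethyl-5-propyl-4H-1,3-benzodioxin-4-one F1. MeI and K2CO3 in acetone should give 7-methoxy-2,2-dimethyl-5-propyl-4H-1,3-benzodioxin-4-one F2. KOH in aqueous DMSO followed by acid should open the acetonide to 2-hydroxy-4-methoxy-6-propylbenzoic acid F3. DCC-mediated esterification of F3 with the unchelated phenol of 8 in toluene at rt comes back to the route at 13.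

**Step 8.** The most likely failure is poor positional selectivity: chlorination at C5 of ring B (para to the chelated hydroxyl, the innate preference of salicylate-type phenols) or double chlorination, if the uncatalysed background reaction of the electron-rich ring outruns the amine-directed path. Addition of chlorine to the allyl double bond is a lesser concern.
Fallback: move the chlorination to a monomeric ring B ester, where regioisomers are separated cheaply and the position of chlorine is secured before the depside exists. This does not remove the regiochemical question; it makes a mixture tolerable. It sets out from 5. Heating with methanol in toluene (ketene 9 again) gives methyl 3,5,7-trioxodecanoate F4, not isolated, which is aromatised with Cs2CO3 in methanol and then HCl to methyl 2,4-dihydroxy-6-propylbenzoate F5. MeI and K2CO3 give methyl 2-hydroxy-4-methoxy-6-propylbenzoate F6. Chlorination as in step 8, with chromatographic removal of the regioisomer, gives methyl 3-chloro-2-hydroxy-4-methoxy-6-propylbenzoate F7. KOH in aqueous DMSO and then acid gives 3-chloro-2-hydroxy-4-methoxy-6-propylbenzoic acid F8. DCC esterification of F8 with 8 comes back to the route at 14.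

**Step 5.** The most likely failure is consumption of the acylketene by its own enol oxygen (cyclisation) or by dimerisation before the phenol adds, since the phenol is only moderately nucleophilic and is deactivated by its para ester group. A second acylation at the chelated hydroxyl is a minor concern.
Fallback: form the aryl ester first by ordinary acylation with a simple acid and build ring B on it by cycloaddition, so that no ketene and no poly-beta-carbonyl chain are involved. It sets out from 8. DCC and catalytic DMAP with hex-2-ynoic acid should give allyl 4-(hex-2-ynoyloxy)-2-hydroxy-6-pentylbenzoate F9. Heating F9 with an excess of 1,3-dimethoxy-1-(trimethylsilyloxy)buta-1,3-diene in toluene or xylene at 110–140 °C should give the adduct allyl 4-{[4,6-dimethoxy-2-propyl-6-(trimethylsilyloxy)cyclohexa-1,4-diene-1-carbonyl]oxy}-2-hydroxy-6-pentylbenzoate F10, not isolated. F10 loses methanol and, on acidic work-up, its silyl group, and comes back to the route at 13 (steps 5 to 7 are bypassed). The excess of diene allows for transient silylation of the chelated phenol.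

**Step 3.** The most likely failure is carboxylation at the position between the two hydroxyls, or decarboxylation of the product during the hot reaction or the acidic work-up, because the chelate-controlled carboxylation is reversible.
Fallback: assemble the ring A ester by the same dioxinone chemistry as ring B, which fixes the regiochemistry by construction. It sets out from 3. Dianion acylation with N-methoxy-N-methylhexanamide under the conditions of step 2 should give 6-(2,4-dioxononyl)-2,2-dimethyl-4H-1,3-dioxin-4-one F11. Heating F11 with allyl alcohol in toluene should pass through the acylketene 3,5,7-trioxododec-1-en-1-one F12 and allyl 3,5,7-trioxododecanoate F13, neither isolated. Et3N and then HCl complete the aromatisation, and the sequence comes back to the route at 8 with the step count unchanged.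

## Further compounds

F1 | step 6 | 7-hydroxy-2,2-dimethyl-5-propyl-4H-1,3-benzodioxin-4-one | CCCc1cc(O)cc2OC(C)(C)OC(=O)c12
F2 | step 6 | 7-methoxy-2,2-dimethyl-5-propyl-4H-1,3-benzodioxin-4-one | CCCc1cc(OC)cc2OC(C)(C)OC(=O)c12
F3 | step 6 | 2-hydroxy-4-methoxy-6-propylbenzoic acid | CCCc1cc(OC)cc(O)c1C(=O)O
F4 | step 8 | methyl 3,5,7-trioxodecanoate | CCCC(=O)CC(=O)CC(=O)CC(=O)OC
F5 | step 8 | methyl 2,4-dihydroxy-6-propylbenzoate | CCCc1cc(O)cc(O)c1C(=O)OC
F6 | step 8 | methyl 2-hydroxy-4-methoxy-6-propylbenzoate | CCCc1cc(OC)cc(O)c1C(=O)OC
F7 | step 8 | methyl 3-chloro-2-hydroxy-4-methoxy-6-propylbenzoate | CCCc1cc(OC)c(Cl)c(O)c1C(=O)OC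
F8 | step 8 | 3-chloro-2-hydroxy-4-methoxy-6-propylbenzoic acid | CCCc1cc(OC)c(Cl)c(O)c1C(=O)O
F9 | step 5 | allyl 4-(hex-2-ynoyloxy)-2-hydroxy-6-pentylbenzoate | CCCCCc1cc(OC(=O)C#CCCC)cc(O)c1C(=O)OCC=C
F10 | step 5 | allyl 4-{[4,6-dimethoxy-2-propyl-6-(trimethylsilyloxy)cyclohexa-1,4-diene-1-carbonyl]oxy}-2-hydroxy-6-pentylbenzoate | CCCC1=C(C(=O)Oc2cc(O)c(C(=O)OCC=C)c(CCCCC)c2)C(OC)(O[Si](C)(C)C)C=C(OC)C1
F11 | step 3 | 6-(2,4-dioxononyl)-2,2-dimethyl-4H-1,3-dioxin-4-one | CCCCCC(=O)CC(=O)CC1=CC(=O)OC(C)(C)O1
F12 | step 3 | 3,5,7-trioxododec-1-en-1-one | CCCCCC(=O)CC(=O)CC(=O)C=C=O
F13 | step 3 | allyl 3,5,7-trioxododecanoate | CCCCCC(=O)CC(=O)CC(=O)CC(=O)OCC=C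
A1 | alternative 1 | 1-fluoro-3,5-dimethoxybenzene | COc1cc(F)cc(OC)c1
A2 | alternative 1 | 3,5-dimethoxybenzyne | COC1=CC(OC)=CC#C1
A3 | alternative 1 | pentyllithium | [Li]CCCCC
A4 | alternative 1 | 2,4-dimethoxy-6-pentylbenzoic acid | CCCCCc1cc(OC)cc(OC)c1C(=O)O
A5 | alternative 2 | 2-chloro-4-iodo-1,3-dimethoxy-5-propylbenzene | CCCc1cc(OC)c(Cl)c(OC)c1I
A6 | alternative 2 | tert-butyl 2,4-dihydroxy-6-pentylbenzoate | CCCCCc1cc(O)cc(O)c1C(=O)OC(C)(C)C
A7 | alternative 2 | tert-butyl 4-(3-chloro-2,4-dimethoxy-6-propylbenzoyloxy)-2-hydroxy-6-pentylbenzoate | CCCCCc1cc(OC(=O)c2c(CCC)cc(OC)c(Cl)c2OC)cc(O)c1C(=O)OC(C)(C)C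
A8 | alternative 3 | allyl 4-(hex-2-ynoyloxy)-2-hydroxy-6-pentylbenzoate | CCCCCc1cc(OC(=O)C#CCCC)cc(O)c1C(=O)OCC=C
A9 | alternative 3 | 2-chloro-1,3-dimethoxy-1-(trimethylsilyloxy)buta-1,3-diene | COC(=C)C(Cl)=C(OC)O[Si](C)(C)C
A10 | alternative 3 | allyl 4-(3-chloro-2-hydroxy-4-methoxy-6-propylbenzoyloxy)-2-hydroxy-6-pentylbenzoate | CCCCCc1cc(OC(=O)c2c(CCC)cc(OC)c(Cl)c2O)cc(O)c1C(=O)OCC=C
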